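**Retrosynthetic overview**

1. Numbering is that of the cladiellin skeleton: carbocycle C1–C10; cyclohexane C1, C10–C14; oxepane C1, C2, C3, O, C16, C15, C14; tetrahydrofuran O, C2, C1, C10, C9. The end game runs from the bridged (Z)-C6=C7 oxonene 28: C4 octanoate, then epoxide, allylic alcohol, enone and 1,2-reduction give the C6–OH/C7=C19 unit.
2. Key disconnection (tetrahydrofuran, closed last): C9–O and C8–C9 are made in one operation. A copper carbenoid at C9 (α-diazo ester; the ester is a removable activating group) is trapped by the ring oxygen of a 2,6-cis-6-isopropenyl tetrahydropyran (O, C2–C6), and the bicyclic oxonium ylide undergoes a [2,3] shift that enlarges the pyran by three atoms to the nine-membered ether.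
3. Enabling feature: the tetrahydrofuran oxygen is also a ring atom of the oxonane (O, C2–C9), and C9 lies three atoms from C6 (C9–C8–C7–C6). The oxonane is therefore a 2-alkenyl pyran enlarged by an allyl shift from O to C9, and the C6=C7 alkene left behind maps onto the C6–OH/C7=C19 unit.
4. Precursor 21 (cyclohexane–oxepane–pyran): the oxepane comes from 7-exo opening of a pyran C3–C4 epoxide by C16–OH (sets C3, C4); the pyran from a three-component oxocarbenium allylation and ring-closing metathesis; the cyclohexane from (R)-carvone by aldol at C1 (sets C1, C2) and epoxide opening at C10 by ethoxyacetylide (sets C10, C11, brings the C9 ester arm).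
5. Ring order: cyclohexane (carvone), tetrahydropyran (temporary, later the oxonane), oxepane, then tetrahydrofuran together with the pyran-to-oxonane expansion.

Key step: step 15

Remark on the chemistry: external reagents are assumed to reach the (Z)-C6=C7 alkene and the derived C6 ketone from the same outer face, so the epoxide route gives the C6 epimer and steps 23–24 invert it.

**Route**

Step 1
Reactants: 1 (R)-(−)-carvone
Product: 2 (R)-5-(3-hydroxyprop-1-en-2-yl)-2-methylcyclohex-2-en-1-one (C16–OH)
Conditions: SeO2 (cat.), t-BuOOH, CH2Cl2, 23 °C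
Reagents that add atoms: tert-butyl hydroperoxide, CC(C)(C)OO
Why: SeO2-catalysed allylic hydroxylation (ene reaction, then [2,3] shift of the allylseleninic acid) should oxidise the methyl of the electron-rich 1,1-disubstituted alkene while the enone alkene stays inert; the carvone stereocentre (C14) is untouched.

Step 2
Reactants: 2 allylic alcohol
Product: 3 tert-butyldiphenylsilyl ether of 2
Conditions: t-BuPh2SiCl, imidazole, DMF, 23 °C
Reagents that add atoms: tert-butyl(chloro)diphenylsilane, CC(C)(C)[Si](Cl)(c1ccccc1)c1ccccc1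
Why: Standard silylation of a primary alcohol gives an ether that should survive the bases, hydrides, Lewis acids and zerovalent palladium used before step 12.

Step 3
Reactants: 3 silyl ether; 4 methacrolein
Product: 6 anti aldol adduct (β-hydroxy ketone with new C1–C2 bond), via lithium dienolate 5 (not isolated)
Conditions: LiN(i-Pr)2, THF, −78 °C; then 4, −78 °C; H2O quench
Reagents that add atoms: methacrolein (4), CC(=C)C=O
Why: Kinetic deprotonation at the α′ carbon (C1) and a lithium aldol through a chair Zimmerman–Traxler transition state of the ring (E)-enolate should give the anti adduct, with the aldehyde entering anti to the C14 side chain; this sets C1 and C2.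

Step 4
Reactants: 6 aldol adduct
Product: 7 triethylsilyl ether of 6
Conditions: Et3SiOTf, 2,6-lutidine, CH2Cl2, −78 °C
Reagents that add atoms: triethylsilyl trifluoromethanesulfonate, CC[Si](CC)(CC)OS(=O)(=O)C(F)(F)F
Why: Silyl triflate protection under non-basic conditions blocks retro-aldol cleavage and provides the silyl ether needed as oxygen donor in step 6.

Step 5
Reactants: 7 silyl-protected enone
Product: 9 enol triflate (C10–OTf with C10=C11), via lithium enolate 8 (not isolated)
Conditions: LiBH(s-Bu)3, THF, −78 °C; then PhNTf2, −78 to 0 °C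
Reagents that add atoms: N-phenylbis(trifluoromethanesulfonimide), O=S(=O)(N(c1ccccc1)S(=O)(=O)C(F)(F)F)C(F)(F)F
Why: Conjugate reduction of the 2-methyl enone gives the regiodefined C10–C11 enolate, which is trapped on oxygen (enol triflate formation); C1, C2 and C14 are not affected.

Step 6
Reactants: 9 enol triflate silyl ether; 4 methacrolein; 10 allyltrimethylsilane
Product: 11 C2–O–C6 ether carrying isopropenyl (C7, C8, C19) and allyl (C5, C4) on C6
Conditions: Me3SiOTf (cat.), CH2Cl2, −78 °C
Reagents that add atoms: methacrolein (4), CC(=C)C=O; allyltrimethylsilane (10), C=CC[Si](C)(C)C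
Why: Silyl-modified Sakurai three-component coupling: silyl ether and aldehyde give the (E)-oxocarbenium ion C2–O+=C6, which the allylsilane traps; with C2–H eclipsing the oxocarbenium plane, attack anti to the bulky ring carbon C1 should give the C6 epimer that becomes 2,6-cis in the pyran, and the electron-poor enol triflate cannot act as an internal Prins nucleophile.

Step 7
Reactants: 11 ether enol triflate
Product: 12 pentaene ether with C10–H (trisubstituted C10=C11 alkene)
Conditions: Pd(OAc)2 (cat.), PPh3, HCO2H, n-Bu3N, DMF, 60 °C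
Reagents that add atoms: none
Why: Palladium-catalysed formate reduction of an enol triflate (oxidative addition to zerovalent palladium, formate exchange, loss of CO2, reductive elimination) replaces OTf by H without touching the stereocentres or the silyl ether.

Step 8
Reactants: 12 pentaene ether
Product: 13 C10–C11 epoxide (oxygen anti to the C2 side chain)
Conditions: mCPBA, CH2Cl2, −20 °C
Reagents that add atoms: 3-chloroperoxybenzoic acid, OOC(=O)c1cccc(Cl)c1
Why: Prilezhaev epoxidation should select the only trisubstituted alkene without allylic oxygen and approach anti to the branched substituent on C1; this fixes C11 and, after inversion in step 9, C10.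

Step 9
Reactants: 13 epoxide; 14 ethoxyacetylene
Product: 16 ethyl ester (C10–CH2CO2Et arm and tertiary C11–OH), via ynol ether 15 (not isolated)
Conditions: 14, n-BuLi, THF, −78 °C; BF3·OEt2; then 13; then 1 M H2SO4, THF, 0 °C
Reagents that add atoms: ethoxyacetylene (14), C#COCC; water, O
Why: BF3-promoted alkynylation of an epoxide: the acetylide opens the secondary C10 by trans-diaxial SN2 attack with inversion, C11–OH keeps its configuration, and acid hydration of the ynol ether gives the ester; the trans-diaxial arm and hydroxyl cannot lactonise.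

Step 10
Reactants: 16 ester
Product: 17 2,6-cis-6-isopropenyl-3-methyl-5,6-dihydro-2H-pyran (O, C2, C3=C4, C5, C6)
Conditions: second-generation Grubbs catalyst, RuCl2(=CHPh)(PCy3)(H2IMes) (5 mol %), CH2Cl2, 40 °C
Reagents that add atoms: none
Why: Ring-closing metathesis starts at the monosubstituted allyl alkene and closes onto the C3 isopropenyl-type alkene to give the six-membered trisubstituted alkene with loss of ethylene; the other 1,1-disubstituted alkenes could only give four-membered or tetrasubstituted five-membered rings.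

Step 11
Reactants: 17 dihydropyran
Product: 18 C3–C4 epoxide (oxygen anti to the substituents on C2 and C6)
Conditions: mCPBA, CH2Cl2, 0 °C
Reagents that add atoms: 3-chloroperoxybenzoic acid, OOC(=O)c1cccc(Cl)c1
Why: Prilezhaev epoxidation of the only trisubstituted alkene from the pyran face opposite the two cis substituents places both C–O bonds on the face required for trans-diaxial opening in step 12.

Step 12
Reactants: 18 pyran epoxide
Product: 20 tricyclic diol ester (cyclohexane–oxepane–tetrahydropyran with C4–OH and C11–OH), via epoxy alcohol 19 (not isolated)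
Conditions: Bu4NF, THF, 0 °C; then (1S)-(+)-10-camphorsulfonic acid (cat.), CH2Cl2, 23 °C
Reagents that add atoms: none
Why: After desilylation, acid-catalysed 7-exo epoxide opening by C16–OH at the tertiary C3 (trans-diaxial, inversion) closes the oxepane and leaves C4–OH with retention; attack at C4 would need an eight-membered ring; this sets C3 and C4.

Step 13
Reactants: 20 diol ester
Product: 21 bis(triethylsilyl) ether of 20
Conditions: Et3SiOTf (excess), 2,6-lutidine, CH2Cl2, 0 °C
Reagents that add atoms: triethylsilyl trifluoromethanesulfonate, CC[Si](CC)(CC)OS(=O)(=O)C(F)(F)F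
Why: Silyl triflate protects both the hindered secondary and the tertiary hydroxyl, so that neither alkoxide formation nor O–H insertion interferes in steps 14 and 15.

Step 14
Reactants: 21 bis-silyl ester
Product: 23 α-diazo ester (diazo group on C9), via trifluoroacetyl ester 22 (not isolated)
Conditions: LiN(SiMe3)2, THF, −78 °C; CF3CO2CH2CF3; then MeSO2N3, Et3N, H2O, MeCN, 23 °C
Reagents that add atoms: methanesulfonyl azide, CS(=O)(=O)N=[N+]=[N-]
Why: Detrifluoroacetylative (Regitz-type) diazo transfer: Claisen trifluoroacetylation activates the only enolisable position (C9), and the sulfonyl azide delivers N2 with loss of the trifluoroacetyl group as its sulfonamide.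

Step 15
Reactants: 23 α-diazo ester
Product: 25 ring-expanded tetracyclic ester with (Z)-C6=C7 oxonene and CO2Et on C9, via oxonium ylide 24 (not isolated)
Conditions: Cu(hfacac)2 (5 mol %), CH2Cl2, reflux, slow addition of 23 (0.005 M)
Reagents that add atoms: none
Why: Cu(hfacac)2 converts the diazo ester into an electrophilic copper carbenoid at C9, which is captured by a lone pair of the pyran oxygen through a five-membered transition state; this C9–O bond closes the tetrahydrofuran ring (five-ring closure along C9–C10–C1–C2–O) and gives the bicyclic oxonium ylide 24. The ylide then undergoes a [2,3]-sigmatropic shift over the O–C6–C7=C8 allyl unit: C9–C8 forms, O–C6 breaks, and the pyran is enlarged by three atoms to the oxonane with a new C6=C7 alkene. The closest known reaction type is the copper- or rhodium-catalysed oxonium ylide formation and [2,3] rearrangement of diazo carbonyl compounds tethered to 2-alkenyl tetrahydropyrans, which gives oxabicyclo[6.2.1]undecenes. C9 is the only new stereocentre: it is a bridgehead of the oxabicyclo[6.2.1] system and the suprafacial allyl transfer can only place C8 cis to C3 across the tetrahydrofuran, so the ester occupies the position of the later H9; the (Z)-alkene is expected from the compact envelope transition state that keeps both ring bonds cis. The step needs ylide formation to beat 1,2-hydride shift from C10–H, and attack on the pyran oxygen to beat attack on the oxepane oxygen: the first is favoured by the easy five-ring closure and the copper catalyst, the second because the trans-fused oxepane holds its oxygen anti to C10 and out of reach.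

Step 16
Reactants: 25 ring-expanded ester
Product: 26 ester with C15 methyl (C15=C17 reduced)
Conditions: H2 (1 atm), RhCl(PPh3)3 (10 mol %), benzene, 23 °C
Reagents that add atoms: none
Why: Homogeneous hydrogenation with RhCl(PPh3)3 reduces the 1,1-disubstituted exocyclic alkene but not the trisubstituted ring alkene; hydrogen should add to the face of C15 syn to H14 (anti to C13), as in the hydrogenation of 2-alkyl methylenecycloalkanes to cis products, which sets C15.

Step 17
Reactants: 26 ethyl ester
Product: 27 carboxylic acid (CO2H on C9)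
Conditions: LiOH, THF/MeOH/H2O, 50 °C; then aqueous HCl to pH 3
Reagents that add atoms: lithium hydroxide, [Li+].[OH-]
Why: Saponification of the only ester; the silyl ethers and the bridgehead-type α-alkoxy centre are stable to hydroxide.

Step 18
Reactants: 27 acid
Product: 28 bridged (Z)-oxonene with C9–H (bis-silyl ether)
Conditions: 9-mesityl-10-phenylacridinium tetrafluoroborate (5 mol %), PhSSPh (10 mol %), i-Pr2NEt (20 mol %), CF3CH2OH, 450 nm LEDs, 23 °C
Reagents that add atoms: none
Why: Acridinium photoredox hydrodecarboxylation: oxidation of the carboxylate and loss of CO2 give the α-alkoxy C9 radical, which takes a hydrogen atom from thiophenol; C9 is a bridgehead of the oxabicyclo[6.2.1] core, so only the cis-bridged configuration of H9 can form.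

Step 19
Reactants: 28 bis-silyl ether
Product: 29 diol (C4–OH and C11–OH)
Conditions: Bu4NF, THF, 23 °C
Reagents that add atoms: none
Why: Fluoride-mediated desilylation frees both hydroxyls without affecting the ether rings or the alkene.

Step 20
Reactants: 29 diol; 30 octanoyl chloride
Product: 31 C4 octanoate
Conditions: 30, pyridine, DMAP (cat.), CH2Cl2, 0 to 23 °C
Reagents that add atoms: octanoyl chloride (30), CCCCCCCC(=O)Cl
Why: DMAP-catalysed acylation takes place at the secondary C4–OH; the tertiary axial C11–OH is inert under these conditions.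

Step 21
Reactants: 31 octanoate
Product: 32 C6–C7 epoxide
Conditions: dimethyldioxirane, acetone, −20 °C
Reagents that add atoms: dimethyldioxirane, CC1(C)OO1
Why: Dioxirane epoxidation of the only alkene under neutral conditions; the oxidant should use the open outer face of the (Z)-oxonene, away from the transannular ether bridge.

Step 22
Reactants: 32 epoxide
Product: 33 allylic alcohol with C7=C19 (C6 epimer of the target)
Conditions: Cp2TiCl2, Zn dust, THF, 23 °C (gives Cp2TiCl, trivalent titanium); then 32; aqueous HCl work-up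
Reagents that add atoms: none
Why: Reductive epoxide opening by Cp2TiCl (Nugent–RajanBabu type) gives the tertiary C7 radical, which is trapped by a second Cp2TiCl and undergoes β-hydride elimination toward the methyl group; the ester is tolerated, the exocyclic alkene forms, and C6 keeps the epoxide oxygen with retention.

Step 23
Reactants: 33 allylic alcohol
Product: 34 α-methylene ketone (C6 ketone)
Conditions: Dess–Martin periodinane, CH2Cl2, 0 °C
Reagents that add atoms: Dess–Martin periodinane, CC(=O)OI1(OC(C)=O)(OC(C)=O)OC(=O)c2ccccc12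
Why: Hypervalent iodine oxidation of the secondary allylic alcohol; the tertiary C11–OH and the ester are not affected.

Step 24
Reactants: 34 enone
Product: 35 target CNP0398453.2
Conditions: NaBH4, CeCl3·7H2O, MeOH, −78 °C
Reagents that add atoms: none
Why: Luche 1,2-reduction; hydride should add to C6 from the same outer face that the dioxirane used, so the hydroxyl ends on the inner face, the configuration opposite to 33 and that of the target.

**Compound list**

1 | (R)-(−)-carvone | CC1=CC[C@H](CC1=O)C(C)=C | starting material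
2 | (R)-5-(3-hydroxyprop-1-en-2-yl)-2-methylcyclohex-2-en-1-one | CC1=CC[C@H](CC1=O)C(=C)CO | intermediate
3 | tert-butyldiphenylsilyl ether of 2 | CC1=CC[C@H](CC1=O)C(=C)CO[Si](c2ccccc2)(c3ccccc3)C(C)(C)C | intermediate
4 | methacrolein | CC(=C)C=O | starting material
5 | lithium dienolate of 3 (deprotonated at C1) | [Li]OC1=C[C@@H](CC=C1C)C(=C)CO[Si](c2ccccc2)(c3ccccc3)C(C)(C)C | intermediate
6 | anti aldol adduct (C2–OH, C1 trans to the C14 side chain) | O[C@H](C(C)=C)[C@H]1[C@@H](CC=C(C)C1=O)C(=C)CO[Si](c2ccccc2)(c3ccccc3)C(C)(C)C | intermediate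
7 | triethylsilyl ether of 6 | CC[Si](CC)(CC)O[C@H](C(C)=C)[C@H]1[C@@H](CC=C(C)C1=O)C(=C)CO[Si](c2ccccc2)(c3ccccc3)C(C)(C)C | intermediate
8 | lithium enolate (C10–OLi, C10=C11) | CC[Si](CC)(CC)O[C@H](C(C)=C)[C@H]1[C@@H](CCC(C)=C1O[Li])C(=C)CO[Si](c2ccccc2)(c3ccccc3)C(C)(C)C | intermediate
9 | enol triflate (C10–OTf, C10=C11) | CC[Si](CC)(CC)O[C@H](C(C)=C)[C@H]1[C@@H](CCC(C)=C1OS(=O)(=O)C(F)(F)F)C(=C)CO[Si](c2ccccc2)(c3ccccc3)C(C)(C)C | intermediate
10 | allyltrimethylsilane | C=CC[Si](C)(C)C | starting material
11 | C2–O–C6 ether (C6: isopropenyl, allyl) with enol triflate | C=CC[C@@H](C(C)=C)O[C@H](C(C)=C)[C@H]1[C@@H](CCC(C)=C1OS(=O)(=O)C(F)(F)F)C(=C)CO[Si](c2ccccc2)(c3ccccc3)C(C)(C)C | intermediate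
12 | pentaene ether (C10=C11 alkene) | C=CC[C@@H](C(C)=C)O[C@H](C(C)=C)[C@H]1[C@@H](CCC(C)=C1)C(=C)CO[Si](c2ccccc2)(c3ccccc3)C(C)(C)C | intermediate
13 | C10–C11 epoxide of 12 | C=CC[C@@H](C(C)=C)O[C@H](C(C)=C)[C@H]1[C@@H](CC[C@]2(C)O[C@H]12)C(=C)CO[Si](c3ccccc3)(c4ccccc4)C(C)(C)C | intermediate
14 | ethoxyacetylene | C#COCC | starting material
15 | ynol ether (C10–C≡C–OEt, C11–OH) | C=CC[C@@H](C(C)=C)O[C@H](C(C)=C)[C@H]1[C@@H](CC[C@](C)(O)[C@H]1C#COCC)C(=C)CO[Si](c2ccccc2)(c3ccccc3)C(C)(C)C | intermediate
16 | ethyl ester (C10–CH2CO2Et, C11–OH) | C=CC[C@@H](C(C)=C)O[C@H](C(C)=C)[C@H]1[C@@H](CC[C@](C)(O)[C@H]1CC(=O)OCC)C(=C)CO[Si](c2ccccc2)(c3ccccc3)C(C)(C)C | intermediate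
17 | 2,6-cis dihydropyran (C3=C4) | CC(=C)[C@@H]1CC=C(C)[C@@H](O1)[C@H]2[C@@H](CC[C@](C)(O)[C@H]2CC(=O)OCC)C(=C)CO[Si](c3ccccc3)(c4ccccc4)C(C)(C)C | intermediate
18 | pyran C3–C4 epoxide | CC(=C)[C@@H]1C[C@H]3O[C@@]3(C)[C@@H](O1)[C@H]2[C@@H](CC[C@](C)(O)[C@H]2CC(=O)OCC)C(=C)CO[Si](c4ccccc4)(c5ccccc5)C(C)(C)C | intermediate
19 | epoxy alcohol (C16–OH free) | CC(=C)[C@@H]1C[C@H]3O[C@@]3(C)[C@@H](O1)[C@H]2[C@@H](CC[C@](C)(O)[C@H]2CC(=O)OCC)C(=C)CO | intermediate
20 | tricyclic diol ester (cyclohexane–oxepane–tetrahydropyran; C4–OH, C11–OH, C15=C17, C6 isopropenyl) | CC(=C)[C@@H]1C[C@@H](O)[C@]2(C)OCC(=C)[C@@H]3CC[C@](C)(O)[C@@H](CC(=O)OCC)[C@H]3[C@@H]2O1 | intermediate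
21 | bis(triethylsilyl) ether of 20 | CC(=C)[C@@H]1C[C@@H](O[Si](CC)(CC)CC)[C@]2(C)OCC(=C)[C@@H]3CC[C@](C)(O[Si](CC)(CC)CC)[C@@H](CC(=O)OCC)[C@H]3[C@@H]2O1 | intermediate
22 | α-trifluoroacetyl ester (C9 epimers) | CC(=C)[C@@H]1C[C@@H](O[Si](CC)(CC)CC)[C@]2(C)OCC(=C)[C@@H]3CC[C@](C)(O[Si](CC)(CC)CC)[C@@H](C(C(=O)C(F)(F)F)C(=O)OCC)[C@H]3[C@@H]2O1 | intermediate
23 | α-diazo ester (diazo on C9) | CC(=C)[C@@H]1C[C@@H](O[Si](CC)(CC)CC)[C@]2(C)OCC(=C)[C@@H]3CC[C@](C)(O[Si](CC)(CC)CC)[C@@H](C(=[N+]=[N-])C(=O)OCC)[C@H]3[C@@H]2O1 | intermediate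
24 | bicyclic oxonium ylide (O bonded to C2, C6, C9) | CC(=C)[C@@H]1C[C@@H](O[Si](CC)(CC)CC)[C@]2(C)OCC(=C)[C@@H]3CC[C@](C)(O[Si](CC)(CC)CC)[C@H]4[C-](C(=O)OCC)[O+]1[C@H]2[C@@H]34 | intermediate
25 | ring-expanded tetracyclic ester ((Z)-C6=C7, CO2Et on C9) | C/C1=C/C[C@@H](O[Si](CC)(CC)CC)[C@]2(C)OCC(=C)[C@@H]3CC[C@](C)(O[Si](CC)(CC)CC)[C@@H]4[C@H]3[C@@H]2O[C@]4(C1)C(=O)OCC | intermediate
26 | ester with C15 methyl | C/C1=C/C[C@@H](O[Si](CC)(CC)CC)[C@]2(C)OC[C@H](C)[C@@H]3CC[C@](C)(O[Si](CC)(CC)CC)[C@@H]4[C@H]3[C@@H]2O[C@]4(C1)C(=O)OCC | intermediate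
27 | carboxylic acid (CO2H on C9) | C/C1=C/C[C@@H](O[Si](CC)(CC)CC)[C@]2(C)OC[C@H](C)[C@@H]3CC[C@](C)(O[Si](CC)(CC)CC)[C@@H]4[C@H]3[C@@H]2O[C@]4(C1)C(=O)O | intermediate
28 | bridged (Z)-oxonene, C9–H, bis-silyl ether | C/C1=C/C[C@@H](O[Si](CC)(CC)CC)[C@]2(C)OC[C@H](C)[C@@H]3CC[C@](C)(O[Si](CC)(CC)CC)[C@@H]4[C@H]3[C@@H]2O[C@H]4C1 | intermediate
29 | diol (C4–OH, C11–OH) | C/C1=C/C[C@@H](O)[C@]2(C)OC[C@H](C)[C@@H]3CC[C@](C)(O)[C@@H]4[C@H]3[C@@H]2O[C@H]4C1 | intermediate
30 | octanoyl chloride | CCCCCCCC(=O)Cl | starting material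
31 | C4 octanoate | C/C1=C/C[C@@H](OC(=O)CCCCCCC)[C@]2(C)OC[C@H](C)[C@@H]3CC[C@](C)(O)[C@@H]4[C@H]3[C@@H]2O[C@H]4C1 | intermediate
32 | C6–C7 epoxide | C[C@]12O[C@H]1C[C@@H](OC(=O)CCCCCCC)[C@]3(C)OC[C@H](C)[C@@H]4CC[C@](C)(O)[C@@H]5[C@H]4[C@@H]3O[C@H]5C2 | intermediate
33 | allylic alcohol, C6 epimer of the target | C=C1[C@@H](O)C[C@@H](OC(=O)CCCCCCC)[C@]2(C)OC[C@H](C)[C@@H]3CC[C@](C)(O)[C@@H]4[C@H]3[C@@H]2O[C@H]4C1 | intermediate
34 | α-methylene ketone (C6 ketone) | C=C1C(=O)C[C@@H](OC(=O)CCCCCCC)[C@]2(C)OC[C@H](C)[C@@H]3CC[C@](C)(O)[C@@H]4[C@H]3[C@@H]2O[C@H]4C1 | intermediate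
35 | CNP0398453.2 | C=C1C[C@@H]2O[C@H]3[C@H]4[C@@H](CC[C@](C)(O)[C@H]42)[C@@H](C)CO[C@@]3(C)[C@H](OC(=O)CCCCCCC)C[C@H]1O | target

**Step count and risks**

Total step count: 24. Longest linear sequence: 24 steps (1 to 35).

Steps most likely to fail:

Step 15. The carbenoid may suffer a 1,2-hydride shift from C10–H to give the C9=C10 enoate, or may form an ylide at the oxepane oxygen, before the five-membered ylide at the pyran oxygen is reached. The fallback sets out from 21 and avoids the metal carbene. Enolisation with KN(SiMe3)2 and oxidation with 2-(phenylsulfonyl)-3-phenyloxaziridine would give the α-hydroxy ester F1. Tf2O and 2,6-di-tert-butyl-4-methylpyridine at −78 °C would give the α-triflyloxy ester F2. On warming, F2 should alkylate the neighbouring pyran oxygen (five-membered oxonium triflate, neighbouring-group participation), and deprotonation at C9 by the hindered base should generate the same ylide 24, whose [2,3] shift returns to 25. This fallback is less precedented than the main step.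

Step 6. The silyl ether may be lost without C–O bond formation, the allylic C2–O bond may ionise under the silyl triflate, or facial selectivity at C6 may be poor. The fallback sets out from 9 and builds the acetal stepwise. PPTS in MeOH would give the alcohol F3; methacryloyl chloride, Et3N and DMAP the methacrylate F4; i-Bu2AlH at −78 °C followed by Ac2O, pyridine and DMAP (reductive acetylation) the α-acetoxy ether F5. Allylation of F5 with allyltrimethylsilane and BF3·OEt2 at −78 °C returns to 11, with the Lewis acid and temperature free to be tuned for the C6 selectivity.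

Step 8. The peracid may attack the face of C10=C11 syn to the C2 side chain, which would invert both C10 and C11. The fallback sets out from 12 and uses the halohydrin route, which delivers oxygen to the opposite face. N-bromosuccinimide in wet THF would form the bromonium ion on the face the peracid prefers, and water would open it at the tertiary C11 from the other face to give the bromohydrin F6. K2CO3 in MeOH then closes the epoxide and returns to 13.

Further compounds
F1 | step 15 | α-hydroxy ester (OH on C9, both epimers) | CC(=C)[C@@H]1C[C@@H](O[Si](CC)(CC)CC)[C@]2(C)OCC(=C)[C@@H]3CC[C@](C)(O[Si](CC)(CC)CC)[C@@H](C(O)C(=O)OCC)[C@H]3[C@@H]2O1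
F2 | step 15 | α-triflyloxy ester (OTf on C9) | CC(=C)[C@@H]1C[C@@H](O[Si](CC)(CC)CC)[C@]2(C)OCC(=C)[C@@H]3CC[C@](C)(O[Si](CC)(CC)CC)[C@@H](C(OS(=O)(=O)C(F)(F)F)C(=O)OCC)[C@H]3[C@@H]2O1
F3 | step 6 | C2 alcohol with enol triflate | O[C@H](C(C)=C)[C@H]1[C@@H](CCC(C)=C1OS(=O)(=O)C(F)(F)F)C(=C)CO[Si](c2ccccc2)(c3ccccc3)C(C)(C)C
F4 | step 6 | C2 methacrylate | CC(=C)C(=O)O[C@H](C(C)=C)[C@H]1[C@@H](CCC(C)=C1OS(=O)(=O)C(F)(F)F)C(=C)CO[Si](c2ccccc2)(c3ccccc3)C(C)(C)C
F5 | step 6 | α-acetoxy ether (acetal carbon C6, both epimers) | CC(=O)OC(C(C)=C)O[C@H](C(C)=C)[C@H]1[C@@H](CCC(C)=C1OS(=O)(=O)C(F)(F)F)C(=C)CO[Si](c2ccccc2)(c3ccccc3)C(C)(C)C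
F6 | step 8 | bromohydrin (C10–Br, C11–OH, trans-diaxial) | C=CC[C@@H](C(C)=C)O[C@H](C(C)=C)[C@H]1[C@@H](CC[C@](C)(O)[C@H]1Br)C(=C)CO[Si](c2ccccc2)(c3ccccc3)C(C)(C)C
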